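Ring C is taken apart at C2–C3 and C4–C4a, a formal cationic [4+2] annulation: the aryloxymethyl cation O1=C2 of a ring A phenol ether adds to the aryl-bearing carbon (C3) of a ring B siloxyalkyne, and the silyl ketenium ion so formed at C4 acylates C4a. The step exploits the local symmetry of ring A about the C8a–C6 axis (C4a and C8 are equivalent before cyclization) and the enol form of the C3–C4 ketone unit. It joins an aryloxymethyl pivalate and an aryl(triisopropylsiloxy)alkyne to the C3=C4 silyl enol ether of the isoflavanone, whose catalytic enantioselective protonation then sets C3.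

Key step: step 9

Remark on the chemistry: the target SMILES corresponds to the 3S configuration; the enantiomer of the protonation catalyst that delivers this sense in step 11 is assigned from the first run.

Step 1
Reactants: 1 phloroglucinol (benzene-1,3,5-triol)
Product: 2 5-[(triisopropylsilyl)oxy]benzene-1,3-diol
Conditions: 1 (3 equiv), TIPSCl (1 equiv), imidazole, DMF, 0 °C → rt
Reagents that add atoms: triisopropylsilyl chloride, CC(C)[Si](Cl)(C(C)C)C(C)C
Why: Statistical monosilylation of a threefold-symmetric triol; the excess of cheap 1 and the bulk of the silyl group should hold the reaction at the mono ether, and unreacted 1 is washed out with water.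

Step 2
Reactants: 2 5-[(triisopropylsilyl)oxy]benzene-1,3-diol
Product: 3 [3,5-bis(methoxymethoxy)phenoxy]triisopropylsilane
Conditions: MOMCl, i-Pr2NEt, CH2Cl2, 0 °C → rt
Reagents that add atoms: chloromethyl methyl ether, COCCl
Why: O-alkylation of both phenols by the chloromethyl ether under amine base (Williamson-type etherification); the aryl silyl ether is inert.

Step 3
Reactants: 3 [3,5-bis(methoxymethoxy)phenoxy]triisopropylsilane
Product: 5 [3,5-bis(methoxymethoxy)-4-(3-methylbut-2-en-1-yl)phenoxy]triisopropylsilane, via aryllithium 4 (not isolated)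
Conditions: n-BuLi, THF, 0 °C; then prenyl bromide, −78 °C → rt
Reagents that add atoms: 1-bromo-3-methylbut-2-ene, CC(C)=CCBr
Why: Directed ortho-metalation at the carbon between the two coordinating MOM ethers (the bulky silyl ether directs poorly), followed by SN2 displacement at the unhindered primary carbon of prenyl bromide.

Step 4
Reactants: 5 [3,5-bis(methoxymethoxy)-4-(3-methylbut-2-en-1-yl)phenoxy]triisopropylsilane
Product: 7 [3,5-bis(methoxymethoxy)-4-(3-methylbut-2-en-1-yl)phenoxy]methyl pivalate, via cesium phenoxide 6 (not isolated)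
Conditions: CsF, ClCH2OPiv, DMF, rt
Reagents that add atoms: chloromethyl pivalate, CC(C)(C)C(=O)OCCl
Why: Fluoride cleaves the unhindered aryl silyl ether and the phenoxide is alkylated at the CH2 carbon of the hindered chloromethyl ester in the same flask (one-pot desilylative Williamson etherification).

Step 5
Reactants: 8 methyl 2-hydroxy-4-methoxybenzoate
Product: 9 methyl 5-bromo-2-hydroxy-4-methoxybenzoate
Conditions: NBS, MeCN, 0 °C → rt
Reagents that add atoms: N-bromosuccinimide, O=C1CCC(=O)N1Br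
Why: Electrophilic aromatic bromination at C5, which is para to the hydroxyl and ortho to the methoxy group, whereas C3 lies between two substituents.

Step 6
Reactants: 9 methyl 5-bromo-2-hydroxy-4-methoxybenzoate
Product: 10 methyl 5-bromo-4-methoxy-2-[(triisopropylsilyl)oxy]benzoate
Conditions: TIPSOTf, 2,6-lutidine, CH2Cl2, 0 °C → rt
Reagents that add atoms: triisopropylsilyl triflate, CC(C)[Si](OS(=O)(=O)C(F)(F)F)(C(C)C)C(C)C
Why: The silyl triflate should silylate the hydrogen-bonded salicylate hydroxyl; the bulky silyl ether is chosen because it keeps this oxygen non-nucleophilic in step 9.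

Step 7
Reactants: 10 methyl 5-bromo-4-methoxy-2-[(triisopropylsilyl)oxy]benzoate
Product: 11 methyl 4-methoxy-5-(3-methylbut-2-en-1-yl)-2-[(triisopropylsilyl)oxy]benzoate
Conditions: tributyl(prenyl)stannane, Pd(PPh3)4 (cat.), DMF, 90 °C
Reagents that add atoms: tributyl(3-methylbut-2-en-1-yl)stannane, CCCC[Sn](CCCC)(CCCC)CC=C(C)C
Why: Stille coupling of the aryl bromide; the allyl unit is expected to be transferred through its less substituted terminus, giving the linear prenyl arene, and no fluoride is present that could cleave the silyl ether.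

Step 8
Reactants: 11 methyl 4-methoxy-5-(3-methylbut-2-en-1-yl)-2-[(triisopropylsilyl)oxy]benzoate
Product: 13 triisopropyl({[4-methoxy-5-(3-methylbut-2-en-1-yl)-2-(triisopropylsilyloxy)phenyl]ethynyl}oxy)silane, via lithium ynolate 12 (not isolated)
Conditions: CH2Br2, lithium 2,2,6,6-tetramethylpiperidide, THF, −78 °C; LiN(SiMe3)2; n-BuLi, −78 °C → rt; then TIPSOTf, −78 °C → 0 °C
Reagents that add atoms: dibromomethane, BrCBr; triisopropylsilyl triflate, CC(C)[Si](OS(=O)(=O)C(F)(F)F)(C(C)C)C(C)C
Why: Kowalski ester homologation stopped at the ynolate: dibromomethyllithium adds to the ester, bromine–lithium exchange on the dibromo enolate triggers a 1,2-aryl shift to the ynolate, and the bulky silyl triflate silylates it on oxygen.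

Step 9
Reactants: 7 [3,5-bis(methoxymethoxy)-4-(3-methylbut-2-en-1-yl)phenoxy]methyl pivalate and 13 triisopropyl({[4-methoxy-5-(3-methylbut-2-en-1-yl)-2-(triisopropylsilyloxy)phenyl]ethynyl}oxy)silane
Product: 16 5,7-bis(methoxymethoxy)-6-(3-methylbut-2-en-1-yl)-3-[4-methoxy-5-(3-methylbut-2-en-1-yl)-2-(triisopropylsilyloxy)phenyl]-4-(triisopropylsilyloxy)-2H-chromene, via aryloxymethyl oxocarbenium triflate 14 (not isolated), via silyl ketenium triflate 15 (not isolated)
Conditions: 7, 13 (1.5 equiv), 2,6-di-tert-butyl-4-methylpyridine, CH2Cl2, −78 °C; TMSOTf (1.1 equiv) added last, −78 °C → −40 °C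
Reagents that add atoms: none
Why: Proposed new method: TMSOTf silylates the pivalate carbonyl of 7 and ionizes the acyloxy acetal to the aryloxymethyl oxocarbenium ion 14 (or its covalent triflate), whose CH2 carbon (C2) is attacked by the aryl-bearing carbon of siloxyalkyne 13 (C3), the carbon made nucleophilic by the ynol oxygen, to give silyl ketenium ion 15; its sp carbon (C4) then acylates the ortho carbon of the aryloxy ring (C4a) and the hindered pyridine takes the proton. The closest known reaction types are the oxa-Povarov reaction of aryl oxocarbenium ions with alkenes, the addition of siloxyalkynes to acetal-derived oxocarbenium ions, and the acid-promoted cyclization of siloxyalkyne-derived ketenium ions onto arenes to give silyl enol ethers. Ring C closes by Friedel–Crafts attack of C4a on the ketenium carbon, 6-exo-dig with respect to the C4=O+ bond, so the whole is a stepwise formal [4+2] annulation. No stereocenter is formed, because C3 ends as the sp2 carbon of the C3=C4 silyl enol ether. The step needs one site of ring closure, chemoselective ionization and C- rather than O-capture of 15: the two ortho carbons of 7 are equivalent by the mirror plane through O1 and C6, the acyloxy acetal should ionize at a temperature at which aryl MOM ethers do not yet react with TMSOTf, the siloxyalkyne is far more nucleophilic than the prenyl olefins, and the bulky silyl group keeps the 2'-oxygen of ring B from adding to C4.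

Step 10
Reactants: 16 5,7-bis(methoxymethoxy)-6-(3-methylbut-2-en-1-yl)-3-[4-methoxy-5-(3-methylbut-2-en-1-yl)-2-(triisopropylsilyloxy)phenyl]-4-(triisopropylsilyloxy)-2H-chromene
Product: 17 6-(3-methylbut-2-en-1-yl)-3-[4-methoxy-5-(3-methylbut-2-en-1-yl)-2-(triisopropylsilyloxy)phenyl]-5,7-bis(triethylsilyloxy)-4-(triisopropylsilyloxy)-2H-chromene
Conditions: TESOTf, 2,2'-bipyridyl, CH2Cl2, 0 °C → rt
Reagents that add atoms: triethylsilyl triflate, CC[Si](CC)(CC)OS(=O)(=O)C(F)(F)F
Why: Silyl triflate/2,2'-bipyridyl exchange of aromatic MOM ethers into aryl silyl ethers under non-acidic conditions, which should leave the silyl enol ether and the olefins untouched; it is done before C3 is stereogenic so that no acetal has to be cleaved next to the epimerizable center later.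

Step 11
Reactants: 17 6-(3-methylbut-2-en-1-yl)-3-[4-methoxy-5-(3-methylbut-2-en-1-yl)-2-(triisopropylsilyloxy)phenyl]-5,7-bis(triethylsilyloxy)-4-(triisopropylsilyloxy)-2H-chromene
Product: 18 (3S)-3-[4-methoxy-5-(3-methylbut-2-en-1-yl)-2-(triisopropylsilyloxy)phenyl]-6-(3-methylbut-2-en-1-yl)-5,7-bis(triethylsilyloxy)chroman-4-one
Conditions: 3,3'-bis(2,4,6-triisopropylphenyl)-1,1'-binaphthyl-2,2'-diyl N-triflylthiophosphoramide (10 mol %, the enantiomer that gives the 3S configuration), PhOH, toluene, rt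
Reagents that add atoms: none
Why: Chiral Brønsted acid-catalyzed enantioselective protonation of the silyl enol ether of an α-aryl cyclic ketone: the chiral acid delivers the proton to one face of C3 of the planar enol ether (catalyst control of the new stereocenter), and phenol takes over the silyl group and turns the catalyst over.

Step 12
Reactants: 18 (3S)-3-[4-methoxy-5-(3-methylbut-2-en-1-yl)-2-(triisopropylsilyloxy)phenyl]-6-(3-methylbut-2-en-1-yl)-5,7-bis(triethylsilyloxy)chroman-4-one
Product: 19 (3S)-5,7-dihydroxy-3-[2-hydroxy-4-methoxy-5-(3-methylbut-2-en-1-yl)phenyl]-6-(3-methylbut-2-en-1-yl)chroman-4-one (target, CNP0282256.1)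
Conditions: TBAF, AcOH (1:1), THF, 0 °C
Reagents that add atoms: none
Why: Buffered fluoride should cleave the three aryl silyl ethers (desilylation); acetic acid keeps the medium from turning basic so that the C3–H next to the ketone is not exchanged, and the prenyl groups are inert.

Compound list
1 | phloroglucinol (benzene-1,3,5-triol) | Oc1cc(O)cc(O)c1 | starting material
2 | 5-[(triisopropylsilyl)oxy]benzene-1,3-diol | CC(C)[Si](Oc1cc(O)cc(O)c1)(C(C)C)C(C)C | intermediate
3 | [3,5-bis(methoxymethoxy)phenoxy]triisopropylsilane | COCOc1cc(OCOC)cc(O[Si](C(C)C)(C(C)C)C(C)C)c1 | intermediate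
4 | 2,6-bis(methoxymethoxy)-4-[(triisopropylsilyl)oxy]phenyllithium | [Li]c1c(OCOC)cc(O[Si](C(C)C)(C(C)C)C(C)C)cc1OCOC | intermediate
5 | [3,5-bis(methoxymethoxy)-4-(3-methylbut-2-en-1-yl)phenoxy]triisopropylsilane | COCOc1cc(O[Si](C(C)C)(C(C)C)C(C)C)cc(OCOC)c1CC=C(C)C | intermediate
6 | cesium 3,5-bis(methoxymethoxy)-4-(3-methylbut-2-en-1-yl)phenolate | [Cs+].[O-]c1cc(OCOC)c(CC=C(C)C)c(OCOC)c1 | intermediate
7 | [3,5-bis(methoxymethoxy)-4-(3-methylbut-2-en-1-yl)phenoxy]methyl pivalate | CC(C)(C)C(=O)OCOc1cc(OCOC)c(CC=C(C)C)c(OCOC)c1 | intermediate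
8 | methyl 2-hydroxy-4-methoxybenzoate | COC(=O)c1ccc(OC)cc1O | starting material
9 | methyl 5-bromo-2-hydroxy-4-methoxybenzoate | COC(=O)c1cc(Br)c(OC)cc1O | intermediate
10 | methyl 5-bromo-4-methoxy-2-[(triisopropylsilyl)oxy]benzoate | COC(=O)c1cc(Br)c(OC)cc1O[Si](C(C)C)(C(C)C)C(C)C | intermediate
11 | methyl 4-methoxy-5-(3-methylbut-2-en-1-yl)-2-[(triisopropylsilyl)oxy]benzoate | COC(=O)c1cc(CC=C(C)C)c(OC)cc1O[Si](C(C)C)(C(C)C)C(C)C | intermediate
12 | lithium 2-[4-methoxy-5-(3-methylbut-2-en-1-yl)-2-(triisopropylsilyloxy)phenyl]ethynolate | [Li+].[O-]C#Cc1cc(CC=C(C)C)c(OC)cc1O[Si](C(C)C)(C(C)C)C(C)C | intermediate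
13 | triisopropyl({[4-methoxy-5-(3-methylbut-2-en-1-yl)-2-(triisopropylsilyloxy)phenyl]ethynyl}oxy)silane | CC(C)[Si](OC#Cc1cc(CC=C(C)C)c(OC)cc1O[Si](C(C)C)(C(C)C)C(C)C)(C(C)C)C(C)C | intermediate
14 | [3,5-bis(methoxymethoxy)-4-(3-methylbut-2-en-1-yl)phenyl](methylidene)oxonium triflate | C=[O+]c1cc(OCOC)c(CC=C(C)C)c(OCOC)c1.[O-]S(=O)(=O)C(F)(F)F | intermediate
15 | O-triisopropylsilyl ketenium triflate carrying the aryloxymethyl group and the ring B aryl group on the terminal carbon | CC(C)[Si]([O+]=C=C(COc1cc(OCOC)c(CC=C(C)C)c(OCOC)c1)c1cc(CC=C(C)C)c(OC)cc1O[Si](C(C)C)(C(C)C)C(C)C)(C(C)C)C(C)C.[O-]S(=O)(=O)C(F)(F)F | intermediate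
16 | 5,7-bis(methoxymethoxy)-6-(3-methylbut-2-en-1-yl)-3-[4-methoxy-5-(3-methylbut-2-en-1-yl)-2-(triisopropylsilyloxy)phenyl]-4-(triisopropylsilyloxy)-2H-chromene | CC(C)[Si](OC1=C(COc2cc(OCOC)c(CC=C(C)C)c(OCOC)c12)c1cc(CC=C(C)C)c(OC)cc1O[Si](C(C)C)(C(C)C)C(C)C)(C(C)C)C(C)C | intermediate
17 | 6-(3-methylbut-2-en-1-yl)-3-[4-methoxy-5-(3-methylbut-2-en-1-yl)-2-(triisopropylsilyloxy)phenyl]-5,7-bis(triethylsilyloxy)-4-(triisopropylsilyloxy)-2H-chromene | CC[Si](CC)(CC)Oc1cc2OCC(c3cc(CC=C(C)C)c(OC)cc3O[Si](C(C)C)(C(C)C)C(C)C)=C(O[Si](C(C)C)(C(C)C)C(C)C)c2c(O[Si](CC)(CC)CC)c1CC=C(C)C | intermediate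
18 | (3S)-3-[4-methoxy-5-(3-methylbut-2-en-1-yl)-2-(triisopropylsilyloxy)phenyl]-6-(3-methylbut-2-en-1-yl)-5,7-bis(triethylsilyloxy)chroman-4-one | COc1cc(O[Si](C(C)C)(C(C)C)C(C)C)c([C@H]2COc3cc(O[Si](CC)(CC)CC)c(CC=C(C)C)c(O[Si](CC)(CC)CC)c3C2=O)cc1CC=C(C)C | intermediate
19 | (3S)-5,7-dihydroxy-3-[2-hydroxy-4-methoxy-5-(3-methylbut-2-en-1-yl)phenyl]-6-(3-methylbut-2-en-1-yl)chroman-4-one | COc1cc(O)c([C@H]2COc3cc(O)c(CC=C(C)C)c(O)c3C2=O)cc1CC=C(C)C | target

Total step count: 12. Longest linear sequence: 8 steps (steps 1–4 or 5–8, then 9–12).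

Steps most likely to fail

Step 9 (proposed new method). What may go wrong: ionization of the aryl MOM acetals by the silyl triflate, alkylation of a second electron-rich ring by the oxocarbenium ion, and loss of the silyl group from the ketenium ion to a ketene that is consumed by oligomerization or O-capture. The fallback makes the same two bonds one after the other by known reactions and without a cationic C2. It sets out from 11 and 5. Kowalski homologation of 11, with ynolate 12 quenched by acidic ethanol, should give ethyl [4-methoxy-5-(3-methylbut-2-en-1-yl)-2-(triisopropylsilyloxy)phenyl]acetate F1. Methylenation of F1 (paraformaldehyde, K2CO3, Bu4NI, DMF) should give ethyl 2-[4-methoxy-5-(3-methylbut-2-en-1-yl)-2-(triisopropylsilyloxy)phenyl]prop-2-enoate F2. TBAF on 5 should give 3,5-bis(methoxymethoxy)-4-(3-methylbut-2-en-1-yl)phenol F3. Oxa-Michael addition of F3 to F2 (cat. DBU, MeCN) should give the racemic ethyl 3-aryloxy-2-arylpropanoate F4. Me3SnOH should hydrolyze F4 to the 3-aryloxy-2-arylpropanoic acid F5 without touching the silyl ether. TFAA (CH2Cl2, 0 °C) should close ring C by intramolecular Friedel–Crafts acylation, at either of the two equivalent ortho carbons, to the racemic 5,7-bis(methoxymethoxy)isoflavanone F6. TIPSOTf/Et3N then converts F6 into the silyl enol ether, and the route is rejoined at 16.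

Step 11. What may go wrong: slow proton transfer to the hindered, tetrasubstituted triisopropylsilyl enol ether and poor facial selectivity at C3. The fallback sets out from 17. Mild hydrolysis (dilute HCl, THF, 0 °C) should give the racemic 5,7-bis(triethylsilyloxy)isoflavanone F7. Noyori-type asymmetric transfer hydrogenation with dynamic kinetic resolution (RuCl[(S,S)-TsDPEN](p-cymene), HCO2H/Et3N) should give the cis-(3S,4S)-isoflavan-4-ol F8, the catalyst fixing C4 and the rapidly equilibrating C3 following to the cis isomer. Dess–Martin periodinane (NaHCO3, CH2Cl2) oxidizes F8 without base and rejoins the route at 18.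

Step 8. What may go wrong: incomplete carbenoid rearrangement on the hindered, electron-rich ester, C- instead of O-silylation of the ynolate, and attack of the lithium bases on the neighbouring aryl silyl ether. The fallback sets out from 11 and reaches the ynolate by oxidation of an acetylide. LiAlH4 should give [4-methoxy-5-(3-methylbut-2-en-1-yl)-2-(triisopropylsilyloxy)phenyl]methanol F9. MnO2 should give the benzaldehyde F10. Lithiated trimethylsilyldiazomethane (Colvin rearrangement, THF, −78 °C → rt) should give the terminal arylacetylene F11. n-BuLi gives the lithium acetylide F12, which lithium tert-butyl peroxide (from t-BuOOH and LiN(SiMe3)2) oxidizes to ynolate 12. TIPSOTf then rejoins the route at 13.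

Further compounds
F1 | step 9 | ethyl [4-methoxy-5-(3-methylbut-2-en-1-yl)-2-(triisopropylsilyloxy)phenyl]acetate | CCOC(=O)Cc1cc(CC=C(C)C)c(OC)cc1O[Si](C(C)C)(C(C)C)C(C)C
F2 | step 9 | ethyl 2-[4-methoxy-5-(3-methylbut-2-en-1-yl)-2-(triisopropylsilyloxy)phenyl]prop-2-enoate | CCOC(=O)C(=C)c1cc(CC=C(C)C)c(OC)cc1O[Si](C(C)C)(C(C)C)C(C)C
F3 | step 9 | 3,5-bis(methoxymethoxy)-4-(3-methylbut-2-en-1-yl)phenol | COCOc1cc(O)cc(OCOC)c1CC=C(C)C
F4 | step 9 | racemic ethyl 3-[3,5-bis(methoxymethoxy)-4-(3-methylbut-2-en-1-yl)phenoxy]-2-[4-methoxy-5-(3-methylbut-2-en-1-yl)-2-(triisopropylsilyloxy)phenyl]propanoate | CCOC(=O)C(COc1cc(OCOC)c(CC=C(C)C)c(OCOC)c1)c1cc(CC=C(C)C)c(OC)cc1O[Si](C(C)C)(C(C)C)C(C)C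
F5 | step 9 | racemic 3-[3,5-bis(methoxymethoxy)-4-(3-methylbut-2-en-1-yl)phenoxy]-2-[4-methoxy-5-(3-methylbut-2-en-1-yl)-2-(triisopropylsilyloxy)phenyl]propanoic acid | OC(=O)C(COc1cc(OCOC)c(CC=C(C)C)c(OCOC)c1)c1cc(CC=C(C)C)c(OC)cc1O[Si](C(C)C)(C(C)C)C(C)C
F6 | step 9 | racemic 5,7-bis(methoxymethoxy)-3-[4-methoxy-5-(3-methylbut-2-en-1-yl)-2-(triisopropylsilyloxy)phenyl]-6-(3-methylbut-2-en-1-yl)chroman-4-one | COCOc1cc2OCC(c3cc(CC=C(C)C)c(OC)cc3O[Si](C(C)C)(C(C)C)C(C)C)C(=O)c2c(OCOC)c1CC=C(C)C
F7 | step 11 | racemic 3-[4-methoxy-5-(3-methylbut-2-en-1-yl)-2-(triisopropylsilyloxy)phenyl]-6-(3-methylbut-2-en-1-yl)-5,7-bis(triethylsilyloxy)chroman-4-one | CC[Si](CC)(CC)Oc1cc2OCC(c3cc(CC=C(C)C)c(OC)cc3O[Si](C(C)C)(C(C)C)C(C)C)C(=O)c2c(O[Si](CC)(CC)CC)c1CC=C(C)C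
F8 | step 11 | (3S,4S)-3-[4-methoxy-5-(3-methylbut-2-en-1-yl)-2-(triisopropylsilyloxy)phenyl]-6-(3-methylbut-2-en-1-yl)-5,7-bis(triethylsilyloxy)chroman-4-ol | COc1cc(O[Si](C(C)C)(C(C)C)C(C)C)c([C@H]2COc3cc(O[Si](CC)(CC)CC)c(CC=C(C)C)c(O[Si](CC)(CC)CC)c3[C@H]2O)cc1CC=C(C)C
F9 | step 8 | [4-methoxy-5-(3-methylbut-2-en-1-yl)-2-(triisopropylsilyloxy)phenyl]methanol | OCc1cc(CC=C(C)C)c(OC)cc1O[Si](C(C)C)(C(C)C)C(C)C
F10 | step 8 | 4-methoxy-5-(3-methylbut-2-en-1-yl)-2-(triisopropylsilyloxy)benzaldehyde | O=Cc1cc(CC=C(C)C)c(OC)cc1O[Si](C(C)C)(C(C)C)C(C)C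
F11 | step 8 | (2-ethynyl-5-methoxy-4-(3-methylbut-2-en-1-yl)phenoxy)triisopropylsilane | C#Cc1cc(CC=C(C)C)c(OC)cc1O[Si](C(C)C)(C(C)C)C(C)C
F12 | step 8 | lithium [4-methoxy-5-(3-methylbut-2-en-1-yl)-2-(triisopropylsilyloxy)phenyl]acetylide | [Li]C#Cc1cc(CC=C(C)C)c(OC)cc1O[Si](C(C)C)(C(C)C)C(C)C
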